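**Retrosynthetic overview**
1. The target is two (2R,3R)-7,8,4'-trihydroxyflavan units joined C4(β)–O–C4(α). Disconnect the interflavanyl C4–O bond (SN1 etherification), which leaves one monomer used in two roles: the all-cis 4α-ol 8 as acceptor and its trichloroacetimidate 9 as donor.
2. Monomer 8 comes from 3-benzyloxyflavone 6 by one asymmetric hydrogenation that sets C2, C3 and C4 (all cis).
3. Flavone 6 comes from flavonol 5, made by aldol condensation and Algar–Flynn–Oyamada (AFO) oxidation of acetophenone 2 and aldehyde 3.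
4. Ring order: rings A and B are bought; ring C is closed in the AFO step and saturated in the hydrogenation; the two halves are then joined through oxygen and all benzyl groups removed.

Assumption: the target is taken exactly as drawn, i.e. upper unit (2R,3R,4R) with 4α-O (all-cis) and lower unit (2R,3R,4S) with 4β-O (3,4-trans).
Assumption: the ligand enantiomer that gives the 2R series in step 4 is written as (R,R); a first screen would confirm this, and the (S,S) salt is equally available.

**Route**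

Step 1
Reactants: 1 2',3',4'-trihydroxyacetophenone (gallacetophenone)
Product: 2 1-[3,4-bis(benzyloxy)-2-hydroxyphenyl]ethan-1-one
Conditions: BnBr (2.1 equiv), K2CO3 (2.2 equiv), acetone, reflux, 6 h
Reagents that add atoms: benzyl bromide, BrCc1ccccc1
Why: Williamson etherification, in which the 2'-OH is hydrogen-bonded to the ketone and least nucleophilic, so only the 3'- and 4'-OH are benzylated.

Step 2
Reactants: 2 1-[3,4-bis(benzyloxy)-2-hydroxyphenyl]ethan-1-one; 3 4-(benzyloxy)benzaldehyde
Product: 5 7,8-bis(benzyloxy)-2-[4-(benzyloxy)phenyl]-3-hydroxy-4H-chromen-4-one, via chalcone 4 (not isolated)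
Conditions: KOH (aq, 5 equiv), EtOH/THF, rt, 24 h; then 30% H2O2 (3 equiv), 0 °C → rt, 4 h; HCl work-up
Reagents that add atoms: hydrogen peroxide, OO
Why: Claisen–Schmidt aldol condensation gives the (E)-2'-hydroxychalcone, and Algar–Flynn–Oyamada oxidative cyclisation closes ring C to the flavonol (the free 6'-position disfavours aurone formation); no stereocentre is formed.

Step 3
Reactants: 5 7,8-bis(benzyloxy)-2-[4-(benzyloxy)phenyl]-3-hydroxy-4H-chromen-4-one
Product: 6 3,7,8-tris(benzyloxy)-2-[4-(benzyloxy)phenyl]-4H-chromen-4-one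
Conditions: BnBr (1.3 equiv), K2CO3 (2 equiv), DMF, 60 °C, 4 h
Reagents that add atoms: benzyl bromide, BrCc1ccccc1
Why: Williamson O-alkylation of the acidic 3-OH masks the chelating 3-hydroxy-4-pyranone unit before hydrogenation and ensures that the later 4-OH is the only free hydroxyl of the monomer.

Step 4
Reactants: 6 3,7,8-tris(benzyloxy)-2-[4-(benzyloxy)phenyl]-4H-chromen-4-one
Product: 8 (2R,3R,4R)-3,7,8-tris(benzyloxy)-2-[4-(benzyloxy)phenyl]-3,4-dihydro-2H-chromen-4-ol (2,3-cis-3,4-cis), via cis-flavanone 7 (not isolated)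
Conditions: catalyst pre-formed from Ru(cod)(2-methylallyl)2 (5 mol %), (R,R)-SINpEt·HBF4 [1,3-bis((R)-1-(1-naphthyl)ethyl)imidazolinium tetrafluoroborate] (10 mol %) and KOt-Bu (10 mol %); H2 (80 bar), toluene, 40 °C, 36 h; recrystallise to ≥99% ee
Reagents that add atoms: none
Why: Proposed new method: the chiral NHC-bound divalent ruthenium hydride adds H2 syn to one enantioface of the tetrasubstituted C2=C3 enol ether (setting C2 and C3 cis, aryl and OBn both α), and the same catalyst then reduces the C4 ketone of flavanone 7 from the β face, anti to the axial 3-OBn and along the axial trajectory, so all three new hydrogens lie on one face and the 4α-ol results; the closest known reaction types are the Ru–NHC asymmetric hydrogenation of flavones and chromones to cis-flavan-4-ols and the heterogeneous hydrogenation of flavonols to racemic 2,3-cis-3,4-cis-diols, neither yet shown enantioselectively on a 3-oxygenated flavone.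

Step 5
Reactants: 8 (2R,3R,4R)-3,7,8-tris(benzyloxy)-2-[4-(benzyloxy)phenyl]-3,4-dihydro-2H-chromen-4-ol (0.55 of the batch; the remaining 0.45 is kept for step 6)
Product: 9 (2R,3S,4R)-3,7,8-tris(benzyloxy)-2-[4-(benzyloxy)phenyl]-3,4-dihydro-2H-chromen-4-yl 2,2,2-trichloroethanimidate
Conditions: Cl3CCN (3 equiv), DBU (0.1 equiv), CH2Cl2, 0 °C, 1 h; concentrate, short plug of Et3N-deactivated silica, use at once
Reagents that add atoms: trichloroacetonitrile, ClC(Cl)(Cl)C#N
Why: Base-catalysed addition of the 4-alkoxide to trichloroacetonitrile (trichloroacetimidate formation) functionalises only the O–H bond of the sole free hydroxyl, so the all-cis arrangement of 8 is kept (the C3 descriptor changes only through CIP priorities).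

Step 6
Reactants: 9 (2R,3S,4R)-3,7,8-tris(benzyloxy)-2-[4-(benzyloxy)phenyl]-3,4-dihydro-2H-chromen-4-yl 2,2,2-trichloroethanimidate; 8 (2R,3R,4R)-3,7,8-tris(benzyloxy)-2-[4-(benzyloxy)phenyl]-3,4-dihydro-2H-chromen-4-ol
Product: 10 (2R,3R,4R)-3,7,8-tris(benzyloxy)-2-[4-(benzyloxy)phenyl]-4-{[(2R,3R,4S)-3,7,8-tris(benzyloxy)-2-[4-(benzyloxy)phenyl]-3,4-dihydro-2H-chromen-4-yl]oxy}-3,4-dihydro-2H-chromene
Conditions: 9 (1.2 equiv), 8 (1.0 equiv), 4 Å MS, TMSOTf (0.1 equiv), CH2Cl2, −78 °C, 1 h; Et3N quench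
Reagents that add atoms: none
Why: Trichloroacetimidate O-alkylation by an SN1 path, in which TMSOTf ionises 9 to the flavan-4-yl cation (stabilised by the para 7-benzyloxy group) and the 4α-OH of 8 captures it on the β face, anti to the α-disposed 3-OBn and 2-aryl groups, so the new C4–O bond is 3,4-trans (4S) while the acceptor keeps its 4R centre; only the imidate ionises at −78 °C and no water is formed, so the kinetic α,β-ether is not scrambled.

Step 7
Reactants: 10 octa-O-benzyl ether from step 6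
Product: 11 (2R,3R,4R)-2-(4-hydroxyphenyl)-4-{[(2R,3R,4S)-3,7,8-trihydroxy-2-(4-hydroxyphenyl)-3,4-dihydro-2H-chromen-4-yl]oxy}-3,4-dihydro-2H-chromene-3,7,8-triol (CNP0241481.2)
Conditions: H2 (1 atm), 20% Pd(OH)2/C, THF/EtOAc 1:1 (no alcohol, no acid), rt, 2–4 h, LC-MS control; filter under Ar, lyophilise
Reagents that add atoms: none
Why: Catalytic hydrogenolysis of the eight O-benzyl groups, in which the secondary, ring-bound and hindered C4–O–C4 ether (like the benzylic C2–O1 bond present in every flavan) is cleaved far more slowly than primary benzyl ethers under neutral conditions, and no stereocentre is touched.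

**Compound list**
1 | 2',3',4'-trihydroxyacetophenone (gallacetophenone) | CC(=O)c1ccc(O)c(O)c1O | starting material
2 | 1-[3,4-bis(benzyloxy)-2-hydroxyphenyl]ethan-1-one | CC(=O)c1ccc(OCc2ccccc2)c(OCc2ccccc2)c1O | intermediate
3 | 4-(benzyloxy)benzaldehyde | O=Cc1ccc(OCc2ccccc2)cc1 | starting material
4 | (E)-1-[3,4-bis(benzyloxy)-2-hydroxyphenyl]-3-[4-(benzyloxy)phenyl]prop-2-en-1-one (chalcone) | O=C(/C=C/c1ccc(OCc2ccccc2)cc1)c1ccc(OCc2ccccc2)c(OCc2ccccc2)c1O | intermediate
5 | 7,8-bis(benzyloxy)-2-[4-(benzyloxy)phenyl]-3-hydroxy-4H-chromen-4-one (flavonol) | O=c1c(O)c(-c2ccc(OCc3ccccc3)cc2)oc2c(OCc3ccccc3)c(OCc3ccccc3)ccc12 | intermediate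
6 | 3,7,8-tris(benzyloxy)-2-[4-(benzyloxy)phenyl]-4H-chromen-4-one | O=c1c(OCc2ccccc2)c(-c2ccc(OCc3ccccc3)cc2)oc2c(OCc3ccccc3)c(OCc3ccccc3)ccc12 | intermediate
7 | (2R,3S)-3,7,8-tris(benzyloxy)-2-[4-(benzyloxy)phenyl]-2,3-dihydro-4H-chromen-4-one (2,3-cis) | c1ccccc1COc1ccc([C@H]2Oc3c(ccc(OCc4ccccc4)c3OCc3ccccc3)C(=O)[C@H]2OCc2ccccc2)cc1 | intermediate
8 | (2R,3R,4R)-3,7,8-tris(benzyloxy)-2-[4-(benzyloxy)phenyl]-3,4-dihydro-2H-chromen-4-ol (all-cis; tetra-O-benzylteracacidin) | c1ccccc1COc1ccc([C@H]2Oc3c(ccc(OCc4ccccc4)c3OCc3ccccc3)[C@@H](O)[C@H]2OCc2ccccc2)cc1 | intermediate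
9 | (2R,3S,4R)-3,7,8-tris(benzyloxy)-2-[4-(benzyloxy)phenyl]-3,4-dihydro-2H-chromen-4-yl 2,2,2-trichloroethanimidate (same all-cis arrangement as 8) | c1ccccc1COc1ccc([C@H]2Oc3c(ccc(OCc4ccccc4)c3OCc3ccccc3)[C@@H](OC(=N)C(Cl)(Cl)Cl)[C@H]2OCc2ccccc2)cc1 | intermediate
10 | (2R,3R,4R)-3,7,8-tris(benzyloxy)-2-[4-(benzyloxy)phenyl]-4-{[(2R,3R,4S)-3,7,8-tris(benzyloxy)-2-[4-(benzyloxy)phenyl]-3,4-dihydro-2H-chromen-4-yl]oxy}-3,4-dihydro-2H-chromene (octa-O-benzyl 4α–O–4β ether) | c1ccccc1COc1ccc([C@H]2Oc3c(ccc(OCc5ccccc5)c3OCc3ccccc3)[C@@H](O[C@H]3c4ccc(OCc5ccccc5)c(OCc5ccccc5)c4O[C@H](c4ccc(OCc5ccccc5)cc4)[C@@H]3OCc3ccccc3)[C@H]2OCc2ccccc2)cc1 | intermediate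
11 | (2R,3R,4R)-2-(4-hydroxyphenyl)-4-{[(2R,3R,4S)-3,7,8-trihydroxy-2-(4-hydroxyphenyl)-3,4-dihydro-2H-chromen-4-yl]oxy}-3,4-dihydro-2H-chromene-3,7,8-triol | Oc1ccc([C@H]2Oc3c(ccc(O)c3O)[C@@H](O[C@H]3c4ccc(O)c(O)c4O[C@H](c4ccc(O)cc4)[C@@H]3O)[C@H]2O)cc1 | target

**Step count and risks**
Total steps: 7. Longest linear sequence: 7 (linear; monomer 8 enters step 5 as donor precursor and step 6 as acceptor).

Steps most likely to fail:

Step 4 (the proposed new asymmetric hydrogenation; the tetrasubstituted enol ether may react slowly or with low ee). Fallback with known chemistry, setting out from 6: heterogeneous syn-hydrogenation over 5% Pt/C (H2 20 bar, EtOAc/THF, 50 °C). This is the established stereochemical course from flavonol derivatives to 2,3-cis-3,4-cis-diols, and Pt spares aryl benzyl ethers far better than Pd. It gives the racemic all-cis alcohol F1. F1 is resolved by preparative SFC on a chiral stationary phase (amylose tris(3,5-dimethylphenylcarbamate)); the (2R,3R,4R) enantiomer is 8, where the fallback rejoins the route.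

Step 6 (imidate 9 may rearrange to the N-alkyl amide before it is captured, or C6 of ring A may compete as nucleophile). Fallback setting out from 8 and bypassing 9: acid-catalysed thiolysis (BnSH 3 equiv, BF3·OEt2 0.2 equiv, CH2Cl2, −30 °C) gives the 4β-benzylsulfanyl flavan F2. F2 (1.2 equiv) and 8 (1 equiv) are then joined by thiophilic activation with AgBF4 (1.5 equiv) and 2,6-di-tert-butyl-4-methylpyridine in THF/CH2Cl2 with 4 Å MS at −40 → 0 °C. The sulfur donor is activated selectively, and the hindered pyridine buffers the HBF4 formed so that the acceptor and product ether are not ionised. The fallback comes back to the route at 10.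

Step 7 (partial hydrogenolysis or solvolysis of the bis-benzylic C4–O–C4 ether once the 7-OH groups are free). Fallback setting out from 8: debenzylate at the monomer stage (H2, Pd/C, EtOAc, rt), which the benzylic 4-OH of flavan-3,4-diols tolerates, to give free (−)-teracacidin F3. F3 is then self-condensed without protecting groups (AgBF4, THF, 0 °C → rt). The 7-OH lets the C4 cation form as a para-quinone methide, and the weakly nucleophilic pyrogallol-type ring A leaves the 4α-OH of a second molecule to trap it on the β face. The 4→O→3 regioisomer and unchanged F3 are removed on Sephadex LH-20. This comes back to the route at target 11, with the labile ether made last and never exposed to a deprotection.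

**Further compounds**
F1 | step 4 | racemic all-cis 3,7,8-tris(benzyloxy)-2-[4-(benzyloxy)phenyl]-3,4-dihydro-2H-chromen-4-ol (1:1 mixture of the 2R,3R,4R and 2S,3S,4S enantiomers) | c1ccccc1COc1ccc([C@H]2Oc3c(ccc(OCc4ccccc4)c3OCc3ccccc3)[C@@H](O)[C@H]2OCc2ccccc2)cc1.c1ccccc1COc1ccc([C@@H]2Oc3c(ccc(OCc4ccccc4)c3OCc3ccccc3)[C@H](O)[C@@H]2OCc2ccccc2)cc1
F2 | step 6 | (2R,3S,4S)-4-(benzylsulfanyl)-3,7,8-tris(benzyloxy)-2-[4-(benzyloxy)phenyl]-3,4-dihydro-2H-chromene (2,3-cis-3,4-trans, 4β-S) | c1ccccc1CS[C@H]1c2ccc(OCc3ccccc3)c(OCc3ccccc3)c2O[C@H](c2ccc(OCc3ccccc3)cc2)[C@@H]1OCc1ccccc1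
F3 | step 7 | (−)-teracacidin, (2R,3R,4R)-2-(4-hydroxyphenyl)-3,4-dihydro-2H-chromene-3,4,7,8-tetrol | Oc1ccc([C@H]2Oc3c(ccc(O)c3O)[C@@H](O)[C@H]2O)cc1
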